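**Plan**

- Numbering is that of the germacrane skeleton: C6 and C8 are the lactone O–CH carbons, C7 the ring-fusion CH, C11/C12/C13 the methylene-lactone carbons, C15 the butenolide carbonyl, C14 the CH2OH on C10. The five-membered ring O8–C8–C7–C11–C12, with C7 and C8 trans and C6 attached to C7, is a paraconic acid once C6 is written as a carboxyl group. It can therefore be made from a 2-acylsuccinate by reduction at C8.
- Retrosynthetic cuts, in order: O14–Si; C5–C6 together with O6–C15 (opens the ten-membered ring and the butenolide); C3–C4 and C5–I (iodo-aldol with methyl propiolate); C11=C13; C8–H and O8–C12 (key step); C7–C8 (Stetter); C9–C10 (auxiliary allylation).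
- Forward order: C3–C10 chain, then the acylsuccinate, then the gamma-lactone (ring 1), then the exo-methylene, then the C4/C5/C15 unit on C3, then the ten-membered ring and the butenolide (rings 2 and 3) in one Ni/Cr operation.
- Stereochemistry: C10 from an oxazolidinone auxiliary; C7 and C8 from the ketoreductase; C3 from a chiral oxazaborolidinium catalyst; C6 from substrate control in the ring closure.

Key step: step 8

Assumption: the oxazaborolidinium-catalysed iodo-aldol is taken to follow the usual formyl C–H···O binding model, with the aldehyde face chosen by the enantiomer of the prolinol-derived ion.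

Abbreviations: PMB = 4-methoxybenzyl; TBDPS = tert-butyldiphenylsilyl; TBS = tert-butyldimethylsilyl.

**Route**

Step 1
Reactants: 1 delta-valerolactone
Product: 3 5-[(4-methoxybenzyl)oxy]pentanoic acid, via potassium 5-hydroxypentanoate 2 (not isolated)
Conditions: KOH (powdered, excess), 4-methoxybenzyl chloride, toluene, reflux; then aq. KOH, MeOH, 60 °C; HCl to pH 3
Reagents that add atoms: 4-methoxybenzyl chloride, COc1ccc(CCl)cc1; potassium hydroxide, [K+].[OH-]
Why: Saponification opens the lactone and the alkoxide is benzylated in the same pot (Williamson etherification); the basic second stage cleaves any PMB ester before acidification.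

Step 2
Reactants: 3 5-[(4-methoxybenzyl)oxy]pentanoic acid; 4 (S)-4-benzyl-2-oxazolidinone
Product: 6 N-acyl oxazolidinone, via mixed pivalic anhydride 5 (not isolated)
Conditions: PivCl, Et3N, THF, –20 °C; then 4, LiCl, –20 °C → rt
Reagents that add atoms: none
Why: N-Acylation of the oxazolidinone through the mixed pivalic anhydride (LiCl/Et3N variant) attaches the auxiliary without a strong base.

Step 3
Reactants: 6 N-acyl oxazolidinone; 7 allyl bromide
Product: 9 (R)-allylated imide, via sodium (Z)-enolate 8 (not isolated)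
Conditions: NaN(SiMe3)2, THF, –78 °C; then allyl bromide, –78 → –40 °C
Reagents that add atoms: none
Why: Auxiliary-controlled enolate alkylation: the chelated (Z)-enolate is shielded on one face by the benzyl group, so allyl bromide enters from the other face and sets C10 as R.

Step 4
Reactants: 9 (R)-allylated imide
Product: 10 (R)-2-allyl-5-[(4-methoxybenzyl)oxy]pentan-1-ol
Conditions: LiBH4, H2O (1 equiv), Et2O, 0 °C
Reagents that add atoms: none
Why: Reductive cleavage of the imide with LiBH4 releases the C14 primary alcohol and the recoverable auxiliary without touching the alkene or C10.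

Step 5
Reactants: 10 (R)-2-allyl-5-[(4-methoxybenzyl)oxy]pentan-1-ol
Product: 11 TBDPS ether of 10
Conditions: tert-butyl(chloro)diphenylsilane, imidazole, CH2Cl2, rt
Reagents that add atoms: tert-butyl(chloro)diphenylsilane, CC(C)(C)[Si](Cl)(c1ccccc1)c1ccccc1
Why: Imidazole-promoted silylation of the primary alcohol gives a robust ether intended to last to the final step.

Step 6
Reactants: 11 TBDPS ether of 10
Product: 13 C8 aldehyde, via vicinal diol 12 (not isolated)
Conditions: OsO4 (2 mol%), NaIO4, 2,6-lutidine, dioxane/H2O (3:1), rt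
Reagents that add atoms: osmium tetroxide, O=[Os](=O)(=O)=O; sodium periodate, [Na+].[O-]I(=O)(=O)=O
Why: Lemieux–Johnson oxidation (dihydroxylation, then periodate cleavage) converts the terminal alkene to the aldehyde and spares the electron-rich PMB ring that ozone could attack.

Step 7
Reactants: 13 C8 aldehyde; 14 dimethyl fumarate
Product: 15 dimethyl 2-acylsuccinate (C7 epimers)
Conditions: 3-benzyl-5-(2-hydroxyethyl)-4-methylthiazolium chloride (20 mol%), Et3N, 1,4-dioxane, 70 °C
Reagents that add atoms: none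
Why: Stetter reaction: the thiazolium-derived acyl anion equivalent of the aldehyde adds 1,4 to the fumarate and forms the C7–C8 bond, leaving C7 free to epimerise.

Step 8
Reactants: 15 dimethyl 2-acylsuccinate (C7 epimers)
Product: 17 trans-paraconate methyl ester, via hydroxy diester 16 (not isolated)
Conditions: ketoreductase (NADPH-dependent, chosen from a screening panel for the 7S,8R outcome), NADP+ (cat.), i-PrOH (10 vol%), phosphate buffer pH 7.5 (KH2PO4/K2HPO4, MgSO4 2 mM), DMSO (10 vol%), 30 °C; then PPTS (cat.), toluene, 40 °C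
Reagents that add atoms: none
Why: The 2-acylsuccinate epimerises at C7 through its enol faster than it is reduced, and the enzyme transfers the NADPH hydride to one face of the C8 carbonyl of the 7S epimer only, giving the (7S,8R) hydroxy diester 16. The new hydroxyl then attacks the C12 methyl ester (5-exo-trig acyl substitution, loss of methanol) and closes the gamma-lactone with the C6 ester and the C9 chain trans. The closest known reaction type is the ketoreductase dynamic reductive kinetic resolution of alpha-substituted beta-keto esters, together with the reduction–lactonisation of 2-acylsuccinates to paraconates. C8 is set by the facial preference of the enzyme and C7 by its discrimination between the interconverting epimers, so both are under catalyst control and the remote C10 centre has no say. The step needs carbonyl-face and epimer selectivity at once; the beta-keto ester acidity of C7–H secures the dynamic regime, and only the C12 ester can lactonise because attack on C6 would give a four-membered ring.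

Step 9
Reactants: 17 trans-paraconate methyl ester
Product: 19 trans-paraconic acid, via dilithium hydroxy succinate 18 (not isolated)
Conditions: LiOH, THF/H2O, 0 °C → rt; then 1 M HCl to pH 3, 0 °C
Reagents that add atoms: lithium hydroxide, [Li+].[OH-]
Why: Saponification cleaves the C6 methyl ester and opens the lactone, and acidification re-closes the five-membered lactone, the only ring size available, leaving C7 and C8 untouched.

Step 10
Reactants: 19 trans-paraconic acid
Product: 20 C6 hydroxymethyl lactone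
Conditions: BH3·SMe2, THF, 0 °C → rt; MeOH quench
Reagents that add atoms: none
Why: Chemoselective borane reduction: the carboxylic acid is reduced through its acyloxyborane much faster than the lactone.

Step 11
Reactants: 20 C6 hydroxymethyl lactone
Product: 21 C6 TBS ether
Conditions: TBSCl, imidazole, CH2Cl2, 0 °C
Reagents that add atoms: tert-butyl(chloro)dimethylsilane, CC(C)(C)[Si](C)(C)Cl
Why: Prompt silylation of the C6 hydroxyl prevents translactonisation and allows enolate chemistry, with a group that can later be removed beside the TBDPS ether.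

Step 12
Reactants: 21 C6 TBS ether
Product: 25 exo-methylene lactone (C11=C13), via lithium enolate 22 (not isolated), via Mannich base 23 (not isolated), via trimethylammonium iodide 24 (not isolated)
Conditions: LiN(iPr)2, THF, –78 °C; Eschenmoser's salt, –78 → 0 °C; then MeI, CH2Cl2, rt; then sat. aq. NaHCO3, rt
Reagents that add atoms: Eschenmoser's salt, C=[N+](C)C.[I-]
Why: Alpha-methylenation of a lactone through its enolate: Mannich alkylation, quaternisation and base-induced loss of trimethylamine install C11=C13, C11 being the only enolisable position.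

Step 13
Reactants: 25 exo-methylene lactone (C11=C13)
Product: 26 C3 primary alcohol
Conditions: DDQ, CH2Cl2/pH 7 phosphate buffer (10:1), 0 °C
Reagents that add atoms: none
Why: Oxidative PMB cleavage by DDQ (hydride abstraction, hydrolysis of the oxocarbenium ion) frees the C3 alcohol and leaves both silyl ethers and the electron-poor alkene.

Step 14
Reactants: 26 C3 primary alcohol
Product: 27 C3 aldehyde
Conditions: Dess–Martin periodinane, NaHCO3, CH2Cl2, 0 °C → rt
Reagents that add atoms: none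
Why: Dess–Martin oxidation gives the aldehyde under buffered, non-basic conditions.

Step 15
Reactants: 27 C3 aldehyde; 28 methyl propiolate
Product: 31 (Z)-iodo-aldol adduct (3S alcohol), via silyl allenolate 29 (not isolated), via trimethylsilyl ether 30 (not isolated)
Conditions: oxazaborolidinium triflimide [from 3,3-diphenyl-1-(o-tolyl)tetrahydro-1H,3H-pyrrolo[1,2-c][1,3,2]oxazaborole and HNTf2] (20 mol%, the enantiomer that delivers 3S), TMSI, CH2Cl2, –78 °C; then aq. citric acid, THF, 0 °C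
Reagents that add atoms: iodotrimethylsilane, C[Si](C)(C)I
Why: Three-component iodo-aldol (iodo-Morita–Baylis–Hillman) reaction: TMSI adds to the propiolate to give the silyl allenolate, which attacks one face of the catalyst-bound aldehyde, forming C3–C4 with C3 as S under catalyst control and the (Z)-iodoalkene.

Step 16
Reactants: 31 (Z)-iodo-aldol adduct (3S alcohol)
Product: 32 C3 isobutyrate
Conditions: isobutyryl chloride, pyridine, CH2Cl2, 0 °C
Reagents that add atoms: isobutyryl chloride, CC(C)C(Cl)=O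
Why: Acylation of the secondary allylic alcohol with the acid chloride and pyridine, without a nucleophilic catalyst that could attack the iodoacrylate, installs the ester of the target.

Step 17
Reactants: 32 C3 isobutyrate
Product: 33 C6 primary alcohol
Conditions: HF·pyridine, pyridine, THF, 0 °C
Reagents that add atoms: none
Why: Selective desilylation: buffered HF·pyridine cleaves the primary TBS ether much faster than the primary TBDPS ether.

Step 18
Reactants: 33 C6 primary alcohol
Product: 34 C6 aldehyde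
Conditions: Dess–Martin periodinane, NaHCO3, CH2Cl2, 0 °C; filtered and used at once
Reagents that add atoms: none
Why: Dess–Martin oxidation under NaHCO3 buffering gives the beta,gamma-unsaturated aldehyde without a base strong enough to enolise it.

Step 19
Reactants: 34 C6 aldehyde
Product: 36 silyl-protected macrocyclic dilactone, via ten-membered carbinol ester 35 (not isolated)
Conditions: CrCl2 (10 equiv), NiCl2 (0.1 equiv), DMSO/THF, rt, slow addition to 2 mM
Reagents that add atoms: none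
Why: Nozaki–Hiyama–Kishi macrocyclisation: zerovalent nickel inserts into the C5–I bond, transmetalation gives a vinylchromium species that adds to the C6 aldehyde with retention of alkene geometry, the chromium alkoxide then acylates itself on the cis C15 ester to close the butenolide, and C6 should form as R by addition to the aldehyde face left open by C7 and C8 in the cyclic transition state (substrate control).

Step 20
Reactants: 36 silyl-protected macrocyclic dilactone
Product: 37 CNP0332805.1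
Conditions: HF·pyridine (excess), THF, 0 °C → rt
Reagents that add atoms: none
Why: Fluoride cleavage of the TBDPS ether under acidic, non-basic conditions spares both lactones, the isobutyrate and the exo-methylene group.

**Compound list**

1 | delta-valerolactone | O=C1CCCCO1 | starting material
2 | potassium 5-hydroxypentanoate (not isolated) | [K+].[O-]C(=O)CCCCO | intermediate
3 | 5-[(4-methoxybenzyl)oxy]pentanoic acid | OC(=O)CCCCOCc1ccc(OC)cc1 | intermediate
4 | (S)-4-benzyl-2-oxazolidinone | O=C1N[C@@H](Cc2ccccc2)CO1 | starting material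
5 | 5-[(4-methoxybenzyl)oxy]pentanoic pivalic anhydride (not isolated) | CC(C)(C)C(=O)OC(=O)CCCCOCc1ccc(OC)cc1 | intermediate
6 | (S)-4-benzyl-3-{5-[(4-methoxybenzyl)oxy]pentanoyl}oxazolidin-2-one | O=C1OC[C@H](Cc2ccccc2)N1C(=O)CCCCOCc1ccc(OC)cc1 | intermediate
7 | allyl bromide | C=CCBr | starting material
8 | sodium (Z)-enolate of 6 (not isolated) | [Na+].[O-]/C(=C\CCCOCc1ccc(OC)cc1)N1[C@@H](Cc2ccccc2)COC1=O | intermediate
9 | (S)-4-benzyl-3-{(R)-2-allyl-5-[(4-methoxybenzyl)oxy]pentanoyl}oxazolidin-2-one | O=C1OC[C@H](Cc2ccccc2)N1C(=O)[C@@H](CC=C)CCCOCc1ccc(OC)cc1 | intermediate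
10 | (R)-2-allyl-5-[(4-methoxybenzyl)oxy]pentan-1-ol | OC[C@@H](CC=C)CCCOCc1ccc(OC)cc1 | intermediate
11 | tert-butyl{[(R)-2-allyl-5-[(4-methoxybenzyl)oxy]pentyl]oxy}diphenylsilane | CC(C)(C)[Si](c1ccccc1)(c1ccccc1)OC[C@@H](CC=C)CCCOCc1ccc(OC)cc1 | intermediate
12 | (4R)-4-(TBDPS-oxymethyl)-7-[(4-methoxybenzyl)oxy]heptane-1,2-diol, C2 epimers (not isolated) | CC(C)(C)[Si](c1ccccc1)(c1ccccc1)OC[C@@H](CC(O)CO)CCCOCc1ccc(OC)cc1 | intermediate
13 | (R)-3-(TBDPS-oxymethyl)-6-[(4-methoxybenzyl)oxy]hexanal | CC(C)(C)[Si](c1ccccc1)(c1ccccc1)OC[C@@H](CC=O)CCCOCc1ccc(OC)cc1 | intermediate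
14 | dimethyl fumarate | COC(=O)/C=C/C(=O)OC | starting material
15 | dimethyl 2-[(R)-3-(TBDPS-oxymethyl)-6-[(4-methoxybenzyl)oxy]hexanoyl]butanedioate, both C7 epimers | COC(=O)CC(C(=O)OC)C(=O)C[C@H](CO[Si](c1ccccc1)(c1ccccc1)C(C)(C)C)CCCOCc1ccc(OC)cc1 | intermediate
16 | dimethyl (S)-2-[(1R,3R)-1-hydroxy-3-(TBDPS-oxymethyl)-6-[(4-methoxybenzyl)oxy]hexyl]butanedioate (not isolated) | COC(=O)[C@@H](CC(=O)OC)[C@H](O)C[C@H](CO[Si](c1ccccc1)(c1ccccc1)C(C)(C)C)CCCOCc1ccc(OC)cc1 | intermediate
17 | methyl (2R,3S)-2-[(R)-2-(TBDPS-oxymethyl)-5-[(4-methoxybenzyl)oxy]pentyl]-5-oxooxolane-3-carboxylate | COC(=O)[C@H]1CC(=O)O[C@@H]1C[C@H](CO[Si](c2ccccc2)(c2ccccc2)C(C)(C)C)CCCOCc2ccc(OC)cc2 | intermediate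
18 | dilithium (S)-2-[(1R,3R)-1-hydroxy-3-(TBDPS-oxymethyl)-6-[(4-methoxybenzyl)oxy]hexyl]butanedioate (not isolated) | [Li+].[Li+].[O-]C(=O)[C@@H](CC([O-])=O)[C@H](O)C[C@H](CO[Si](c1ccccc1)(c1ccccc1)C(C)(C)C)CCCOCc1ccc(OC)cc1 | intermediate
19 | (2R,3S)-2-[(R)-2-(TBDPS-oxymethyl)-5-[(4-methoxybenzyl)oxy]pentyl]-5-oxooxolane-3-carboxylic acid | OC(=O)[C@H]1CC(=O)O[C@@H]1C[C@H](CO[Si](c2ccccc2)(c2ccccc2)C(C)(C)C)CCCOCc2ccc(OC)cc2 | intermediate
20 | (4R,5R)-4-(hydroxymethyl)-5-[(R)-2-(TBDPS-oxymethyl)-5-[(4-methoxybenzyl)oxy]pentyl]oxolan-2-one | OC[C@H]1CC(=O)O[C@@H]1C[C@H](CO[Si](c2ccccc2)(c2ccccc2)C(C)(C)C)CCCOCc2ccc(OC)cc2 | intermediate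
21 | (4R,5R)-4-(TBS-oxymethyl)-5-[(R)-2-(TBDPS-oxymethyl)-5-[(4-methoxybenzyl)oxy]pentyl]oxolan-2-one | CC(C)(C)[Si](C)(C)OC[C@H]1CC(=O)O[C@@H]1C[C@H](CO[Si](c2ccccc2)(c2ccccc2)C(C)(C)C)CCCOCc2ccc(OC)cc2 | intermediate
22 | lithium enolate of 21 (not isolated) | [Li+].CC(C)(C)[Si](C)(C)OC[C@H]1C=C([O-])O[C@@H]1C[C@H](CO[Si](c2ccccc2)(c2ccccc2)C(C)(C)C)CCCOCc2ccc(OC)cc2 | intermediate
23 | (4R,5R)-3-[(dimethylamino)methyl] derivative of 21, C11 epimers (not isolated) | CC(C)(C)[Si](C)(C)OC[C@H]1C(CN(C)C)C(=O)O[C@@H]1C[C@H](CO[Si](c2ccccc2)(c2ccccc2)C(C)(C)C)CCCOCc2ccc(OC)cc2 | intermediate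
24 | trimethylammonium iodide from 23 (not isolated) | [I-].CC(C)(C)[Si](C)(C)OC[C@H]1C(C[N+](C)(C)C)C(=O)O[C@@H]1C[C@H](CO[Si](c2ccccc2)(c2ccccc2)C(C)(C)C)CCCOCc2ccc(OC)cc2 | intermediate
25 | (4R,5R)-4-(TBS-oxymethyl)-5-[(R)-2-(TBDPS-oxymethyl)-5-[(4-methoxybenzyl)oxy]pentyl]-3-methylideneoxolan-2-one | CC(C)(C)[Si](C)(C)OC[C@H]1C(=C)C(=O)O[C@@H]1C[C@H](CO[Si](c2ccccc2)(c2ccccc2)C(C)(C)C)CCCOCc2ccc(OC)cc2 | intermediate
26 | (4R,5R)-4-(TBS-oxymethyl)-5-[(R)-2-(TBDPS-oxymethyl)-5-hydroxypentyl]-3-methylideneoxolan-2-one | CC(C)(C)[Si](C)(C)OC[C@H]1C(=C)C(=O)O[C@@H]1C[C@H](CO[Si](c2ccccc2)(c2ccccc2)C(C)(C)C)CCCO | intermediate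
27 | (R)-4-(TBDPS-oxymethyl)-5-[(2R,3R)-3-(TBS-oxymethyl)-4-methylidene-5-oxooxolan-2-yl]pentanal | CC(C)(C)[Si](C)(C)OC[C@H]1C(=C)C(=O)O[C@@H]1C[C@H](CO[Si](c2ccccc2)(c2ccccc2)C(C)(C)C)CCC=O | intermediate
28 | methyl propiolate | COC(=O)C#C | starting material
29 | 1-iodo-3-methoxy-3-(trimethylsilyloxy)propa-1,2-diene (not isolated) | COC(O[Si](C)(C)C)=C=CI | intermediate
30 | trimethylsilyl ether of 31 (not isolated) | CC(C)(C)[Si](C)(C)OC[C@H]1C(=C)C(=O)O[C@@H]1C[C@H](CO[Si](c2ccccc2)(c2ccccc2)C(C)(C)C)CC[C@H](O[Si](C)(C)C)/C(=C/I)C(=O)OC | intermediate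
31 | methyl (Z)-2-[(1S,4R)-1-hydroxy-4-(TBDPS-oxymethyl)-5-[(2R,3R)-3-(TBS-oxymethyl)-4-methylidene-5-oxooxolan-2-yl]pentyl]-3-iodoprop-2-enoate | CC(C)(C)[Si](C)(C)OC[C@H]1C(=C)C(=O)O[C@@H]1C[C@H](CO[Si](c2ccccc2)(c2ccccc2)C(C)(C)C)CC[C@H](O)/C(=C/I)C(=O)OC | intermediate
32 | methyl (Z)-2-[(1S,4R)-1-(isobutyryloxy)-4-(TBDPS-oxymethyl)-5-[(2R,3R)-3-(TBS-oxymethyl)-4-methylidene-5-oxooxolan-2-yl]pentyl]-3-iodoprop-2-enoate | CC(C)(C)[Si](C)(C)OC[C@H]1C(=C)C(=O)O[C@@H]1C[C@H](CO[Si](c2ccccc2)(c2ccccc2)C(C)(C)C)CC[C@H](OC(=O)C(C)C)/C(=C/I)C(=O)OC | intermediate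
33 | methyl (Z)-2-[(1S,4R)-1-(isobutyryloxy)-4-(TBDPS-oxymethyl)-5-[(2R,3R)-3-(hydroxymethyl)-4-methylidene-5-oxooxolan-2-yl]pentyl]-3-iodoprop-2-enoate | OC[C@H]1C(=C)C(=O)O[C@@H]1C[C@H](CO[Si](c2ccccc2)(c2ccccc2)C(C)(C)C)CC[C@H](OC(=O)C(C)C)/C(=C/I)C(=O)OC | intermediate
34 | methyl (Z)-2-[(1S,4R)-1-(isobutyryloxy)-4-(TBDPS-oxymethyl)-5-[(2R,3S)-3-formyl-4-methylidene-5-oxooxolan-2-yl]pentyl]-3-iodoprop-2-enoate | O=C[C@H]1C(=C)C(=O)O[C@@H]1C[C@H](CO[Si](c2ccccc2)(c2ccccc2)C(C)(C)C)CC[C@H](OC(=O)C(C)C)/C(=C/I)C(=O)OC | intermediate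
35 | (3S,6R,7R,8R,10R)-ten-membered 6-carbinol with 12,8-lactone, 3-isobutyrate, 14-O-TBDPS and C15 methyl ester, 4Z (not isolated; present as its chromium alkoxide) | C=C1C(=O)O[C@@H]2C[C@H](CO[Si](c3ccccc3)(c3ccccc3)C(C)(C)C)CC[C@H](OC(=O)C(C)C)/C(C(=O)OC)=C/[C@@H](O)[C@@H]12 | intermediate
36 | (3S,6R,7S,8R,10R)-3-isobutyryloxy-14-(TBDPS-oxy)germacra-4,11(13)-diene-12,8:15,6-diolide | C=C1C(=O)O[C@@H]2C[C@H](CO[Si](c3ccccc3)(c3ccccc3)C(C)(C)C)CC[C@H](OC(=O)C(C)C)C3=C[C@@H](OC3=O)[C@@H]12 | intermediate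
37 | CNP0332805.1, (3S,6R,7S,8R,10R)-14-hydroxy-3-isobutyryloxygermacra-4,11(13)-diene-12,8:15,6-diolide | C=C1C(=O)O[C@@H]2C[C@H](CO)CC[C@H](OC(=O)C(C)C)C3=C[C@@H](OC3=O)[C@@H]12 | target

**Step count and risks**

Total steps: 20. Longest linear sequence: 20 steps (1 to 37); the route is fully linear.

Steps most likely to fail:

1. Step 8. The screening panel may hold no enzyme that accepts a ketone flanked by two large groups, or reduction may outrun C7 epimerisation so that a plain kinetic resolution with mixed C7 results. Fallback: the C7–C8 bond and both centres are made by an auxiliary-controlled syn-aldol instead of a reduction. It sets out from aldehyde 13 and returns at acid 19. Oxazolidinone 4 is N-acylated (n-BuLi, THF, –78 °C; methyl 4-chloro-4-oxobutanoate) to the succinyl imide F1. Its dibutylboron (Z)-enolate (Bu2BOTf, i-Pr2NEt, CH2Cl2, –78 °C) should add to 13 in the syn sense, and the aldolate closes onto the methyl ester to give the trans lactone imide F2. LiOH/H2O2 (THF/H2O, 0 °C) then removes the auxiliary and gives 19.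

2. Step 19 (with the aldehyde from step 18). While the strained ring closes slowly, the beta,gamma-unsaturated C6 aldehyde may enolise (migration of C11=C13 into conjugation, epimerisation at C7) or oligomerise. Fallback: C11 is kept sp3 through the ring closure by masking the exo-methylene as a thiophenol adduct. It sets out from 25 and returns at 36.
   - PhSH with catalytic Et3N (CH2Cl2, rt) gives the phenylthiomethyl lactone F3.
   - The operations of steps 13 to 18 are repeated on it: DDQ gives the primary alcohol F4; Dess–Martin oxidation gives the aldehyde F5; the catalytic iodo-aldol gives the adduct F6; isobutyryl chloride/pyridine gives the isobutyrate F7; HF·pyridine gives the C6 alcohol F8; Dess–Martin oxidation gives the C6 aldehyde F9, which is no longer allylic.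
   - CrCl2/NiCl2 closes the ring and the butenolide to the macrocyclic sulfide F10.
   - mCPBA (1 equiv, CH2Cl2, –78 °C) gives the sulfoxide F11, whose syn-elimination (toluene, CaCO3, 100 °C) restores C11=C13 and gives 36.

3. Step 15. TMSI may add to the exo-methylene lactone in competition with the propiolate, and the catalyst may discriminate poorly between the aldehyde faces, since the remote C10 centre gives no help at C3. Fallback: C3 is set by reagent-controlled ketone reduction instead of by the aldol step. It sets out from aldehyde 27 and returns at 31. MgI2 and methyl propiolate 28 (CH2Cl2, 0 °C) give the (Z)-iodo-aldol adduct as a mixture of C3 epimers F12. Dess–Martin oxidation gives the iodomethylene keto ester F13. Corey–Bakshi–Shibata reduction with the (R)-B-methyl oxazaborolidine and catecholborane (toluene, –78 °C) should deliver the 3S alcohol 31.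

**Further compounds**

F1 | step 8 | (S)-4-benzyl-3-(4-methoxy-4-oxobutanoyl)oxazolidin-2-one | COC(=O)CCC(=O)N1[C@@H](Cc2ccccc2)COC1=O
F2 | step 8 | (S)-4-benzyl-3-{(2R,3S)-2-[(R)-2-(TBDPS-oxymethyl)-5-[(4-methoxybenzyl)oxy]pentyl]-5-oxooxolane-3-carbonyl}oxazolidin-2-one | O=C1OC[C@H](Cc2ccccc2)N1C(=O)[C@H]3CC(=O)O[C@@H]3C[C@H](CO[Si](c2ccccc2)(c2ccccc2)C(C)(C)C)CCCOCc2ccc(OC)cc2
F3 | step 19 | thiophenol adduct of 25, 3-(phenylthiomethyl) lactone, C11 epimers | CC(C)(C)[Si](C)(C)OC[C@H]1C(CSc2ccccc2)C(=O)O[C@@H]1C[C@H](CO[Si](c2ccccc2)(c2ccccc2)C(C)(C)C)CCCOCc2ccc(OC)cc2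
F4 | step 19 | C3 primary alcohol of the sulfide series | CC(C)(C)[Si](C)(C)OC[C@H]1C(CSc2ccccc2)C(=O)O[C@@H]1C[C@H](CO[Si](c2ccccc2)(c2ccccc2)C(C)(C)C)CCCO
F5 | step 19 | C3 aldehyde of the sulfide series | CC(C)(C)[Si](C)(C)OC[C@H]1C(CSc2ccccc2)C(=O)O[C@@H]1C[C@H](CO[Si](c2ccccc2)(c2ccccc2)C(C)(C)C)CCC=O
F6 | step 19 | (Z)-iodo-aldol adduct (3S) of the sulfide series | CC(C)(C)[Si](C)(C)OC[C@H]1C(CSc2ccccc2)C(=O)O[C@@H]1C[C@H](CO[Si](c2ccccc2)(c2ccccc2)C(C)(C)C)CC[C@H](O)/C(=C/I)C(=O)OC
F7 | step 19 | C3 isobutyrate of the sulfide series | CC(C)(C)[Si](C)(C)OC[C@H]1C(CSc2ccccc2)C(=O)O[C@@H]1C[C@H](CO[Si](c2ccccc2)(c2ccccc2)C(C)(C)C)CC[C@H](OC(=O)C(C)C)/C(=C/I)C(=O)OC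
F8 | step 19 | C6 primary alcohol of the sulfide series | OC[C@H]1C(CSc2ccccc2)C(=O)O[C@@H]1C[C@H](CO[Si](c2ccccc2)(c2ccccc2)C(C)(C)C)CC[C@H](OC(=O)C(C)C)/C(=C/I)C(=O)OC
F9 | step 19 | C6 aldehyde of the sulfide series | O=C[C@H]1C(CSc2ccccc2)C(=O)O[C@@H]1C[C@H](CO[Si](c2ccccc2)(c2ccccc2)C(C)(C)C)CC[C@H](OC(=O)C(C)C)/C(=C/I)C(=O)OC
F10 | step 19 | macrocyclic dilactone with 13-phenylthio group and 14-O-TBDPS | c4ccccc4SCC1C(=O)O[C@@H]2C[C@H](CO[Si](c3ccccc3)(c3ccccc3)C(C)(C)C)CC[C@H](OC(=O)C(C)C)C3=C[C@@H](OC3=O)[C@@H]12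
F11 | step 19 | sulfoxide of F10 | O=S(c4ccccc4)CC1C(=O)O[C@@H]2C[C@H](CO[Si](c3ccccc3)(c3ccccc3)C(C)(C)C)CC[C@H](OC(=O)C(C)C)C3=C[C@@H](OC3=O)[C@@H]12
F12 | step 15 | (Z)-iodo-aldol adduct, mixture of C3 epimers | CC(C)(C)[Si](C)(C)OC[C@H]1C(=C)C(=O)O[C@@H]1C[C@H](CO[Si](c2ccccc2)(c2ccccc2)C(C)(C)C)CCC(O)/C(=C/I)C(=O)OC
F13 | step 15 | (Z)-2-(iodomethylene) 3-keto ester | CC(C)(C)[Si](C)(C)OC[C@H]1C(=C)C(=O)O[C@@H]1C[C@H](CO[Si](c2ccccc2)(c2ccccc2)C(C)(C)C)CCC(=O)/C(=C/I)C(=O)OC
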